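## Structural features

The target (25) is a linear trimer of three six-membered carbocycles joined by two methylene bridges; it has no stereocentre, so every problem is one of constitution and chemoselectivity. The central ring B is a fully substituted benzene: taking the butanoyl-bearing carbon as B1, it carries hydroxyls at B2, B4 and B6 and carbon substituents at B1 (butanoyl), B3 (CH2 to ring A) and B5 (CH2 to ring C). Rings A and C are filicinic acid units, 3,5-dihydroxy-4,4-dimethylcyclohexa-2,5-dien-1-ones acylated at C-2 (acetyl in ring A, propanoyl in ring C) and bound to the bridge through C-6; their gem-dimethyl carbons are not stereogenic. The fragile parts are the strongly acidic, metal-chelating triketone enols and the benzylic-type bridges, which can fragment and recombine under acid or base, and a ring B hydroxyl can close a pyran onto a neighbouring enol carbon. The real difficulty is to put two outer rings that differ by one CH2 group on defined positions of a hexasubstituted arene without any step in which the arms could exchange. The key step uses the strict alternation of oxygen-bearing (B2, B4, B6) and carbon-bearing (B1, B3, B5) atoms of ring B: this is the pattern formed when a ketene unit (B4, B5, B6, B1, supplied as a cyclobutenone) and an alkoxyalkyne (B3, B2) combine head to tail.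

## Logic of the disconnections

25 to 24. The last bonds cut are six O–alkyl bonds: the aryl O–ethyl bonds at B2 and B6 and the four enol O–methyl bonds of rings A and C. Cutting here keeps every acidic, chelating hydroxyl masked until the final operation, so all earlier intermediates are neutral and the bridges never meet free enols or base. The demand is that one reagent cleaves two kinds of ether at low temperature. The B1 ketone assists only the first ortho ether, so a halide-assisted boron reagent is needed.

24 to 22 and 23. The B1–carbonyl bond is cut. B1 is the only hydrogen-bearing carbon of ring B in 22, lies between two alkoxy groups and is para to the B4 hydroxyl, so it is the natural site for the acyl cation from 23. The gain is the direct product of the ring-forming step. The forward reaction must prefer C–H substitution at a doubly flanked position over O-acylation and over attack at the substituted carbons B3 and B5.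

22 to 10 and 17. Ring B is cut at B3–B4 and B1–B2; B4–B5 is broken and re-formed in the forward cascade but stays inside one partner. B4, B5, B6 and B1 with ring C go to 10; B3 and B2 with ring A go to 17. This halves the molecule into two partners of similar size and fixes each outer ring covalently to a different partner, so the arms cannot be interchanged. The demand is a neutral, thermal cascade with head-to-tail regiochemistry, run below the temperature at which the ethyl ynol ether of 17 fragments. Neither partner may contain an acidic hydrogen, which is why both outer rings are carried as bis(methyl enol ethers).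

10 to 6 and 7. The four-membered ring is cut at C-1–C-2 and C-3–C-4, a ketene–alkyne [2+2] in the forward sense, with 8 and 9 as transient species between 6 and 10. This reduces the strained ring to a three-carbon acid chain on ring C and a commercial two-carbon alkyne. The demand is that the acid be activated and dehydrohalogenated without free acid, and that 9 meet an excess of 7 before it dimerises.

6 to 5, 4, and on to 2 and 3. The O–benzyl bond, the two enol O–methyl bonds and the bond between the ring carbon and the chain are cut in turn. The ring carbon between the two ring oxygens of 2 is its natural nucleophilic site, and 3 supplies the three-carbon chain as a conjugate acceptor. A benzyl ester is chosen because it can be removed by hydrogenolysis after O-methylation; a methyl ester could not be hydrolysed next to vinylogous methyl esters. The demand is mono-addition at carbon.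

2 to 1 and 12 to 11. Two C–CH3 bonds at one ring carbon are cut in each case. This leads to two commercial acylphloroglucinols and installs the quaternary carbon by dearomatisation. The demand is to stop the C-methylation at the gem-dimethyl stage.

17 to 12 and 13 (through 14, 15 and 16). The bond between the ring A carbon and the propargylic CH2, and the two enol O–methyl bonds, are cut. The polarity is again natural, nucleophilic ring carbon and propargylic electrophile. The demands are two. The electrophile is labile and is therefore made and used cold, as 14 then 15. And 16 must never be protonated, because a free enol would add across its own ynol ether, so O-methylation is done on the dienolate in the same flask.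

13 to 7. The C(sp)–CH2 bond is cut, the addition of the metalated alkyne to a one-carbon aldehyde. It uses the same commercial alkyne as the other branch. The demand is an acid-free work-up.

## Other disconnections considered

Alternative 1: The cut runs through ring A itself. The bond from the bridge-bearing ring carbon to the ring carbon on the gem-dimethyl side, and the bond from the acetyl-bearing carbon to the ring carbonyl carbon, are disconnected. This leads to 5,7-bis(benzyloxy)chroman-2-one A2, whose C-4 is the future bridge, and the enol lactone 3,3,6-trimethylpyran-2,4-dione A3. In the forward key step the lithium enolate of A2 would open A3 at its lactone carbonyl, and the diketone enolate set free would attack the aryl lactone carbonyl in a Dieckmann-type closure. The product would be the two-ring compound A1 with ring A complete and a ring B phenol released.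
- In its favour: the bridge and its position on ring B exist before ring A is made, so no methylene transfer, no C-alkylation of an acylfilicinic acid and no enol ethers on ring A are needed. The gem-dimethyl group comes in with A3, which avoids over-methylation.
- Against it here: A1 contains only two of the three rings. Ring C, the second bridge and the butanoyl group would still have to be added, most plausibly by a second relay on a second lactone or by methylene transfer, with its exchange risk. The lactone carbonyl of A3 is neopentyl-hindered and competes with its own ketone, and the stabilised diketone enolate is a weak nucleophile for the ring closure.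
- Comparison: on protecting-group burden for ring A this plan is better than the chosen one, and on stereochemistry the two are equal (none to control). On structure it solves one outer ring, whereas the chosen step joins all three rings. Mechanistically it is an ionic, strongly basic acyl-transfer cascade against a neutral pericyclic one. On step economy it is longer for the whole target.

Alternative 2: Both outer rings are cut at the bond between the ester-derived C–O carbon next to the gem-dimethyl group and the acyl-bearing carbon. The precursor is the bis-isoxazole A5, a complete tri-O-benzyl ring B with butanoyl in place and two keto-ester arms. In the forward key step Mo(CO)6 in wet acetonitrile would cleave both N–O bonds, methoxide would drive attack of the unmasked enamine carbons on the two methyl esters, and aqueous acid would remove nitrogen, giving the tri-O-benzyl target A4.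
- In its favour: two rings would form in one operation, the acetyl/propanoyl difference is written into the isoxazole substituents, and the butanoyl group is present from the start. The end game is a neutral hydrogenolysis of benzyl ethers, which is gentler than Lewis-acid dealkylation; on this point it is better than the chosen plan.
- Against it here: A5 is large, and its two different arms must be put one after the other on a symmetrical ring B. The esters are neopentyl-hindered, and N-acylation of the enaminone (pyridinone formation) competes with C-acylation. Stoichiometric zerovalent molybdenum carbonyl is needed, and the benzylic and α-carbonyl hydrogens must survive methoxide.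
- Comparison: it builds two rings against one, and is equal in having no stereochemical issue in the product. Mechanistically it relies on a base-mediated condensation with a real chemoselectivity question, against a regiospecific thermal cascade. The route to A5 would be clearly longer than the routes to 10 and 17.

Alternative 3: Ring B is cut at B5–B6 and B1–B2, into a four-carbon 1-methoxy-1,3-bis(trimethylsilyloxy)diene A7 that carries both arms and the two-carbon acyl ynol ether 1-ethoxyhex-1-yn-3-one A8. In the forward key step a Diels–Alder addition followed by loss of methanol and desilylation would give A6, with butanoyl already at B1, one ethyl ether at B6 and free hydroxyls at B2 and B4.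
- In its favour: it forms the same ring with the same number of new bonds as the chosen step, so on that count it is equal. It is better after the key step: no Friedel–Crafts acylation is needed, and the single aryl ether sits ortho to the ketone where BCl3 alone would remove it.
- Against it here: both arms must sit on one small keto-ester, which needs two enolate alkylations with ring–CH2 electrophiles, the reverse of the natural polarity of the outer rings. The double silylation needs strong base in the presence of the enolisable acetyl and propanoyl groups. The tetrasubstituted diene is hindered and moisture-sensitive, and the ethoxy group of A8 lowers its dienophilicity.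
- Comparison: equal in ring and bond count and shorter in the end game. The chosen plan puts one arm on each partner with natural polarity and needs no strong base near the outer rings. Overall step economy would be similar or worse once the synthesis of A7 is counted.

Key step: step 9

Assumption: the O-methylated outer rings are drawn as the 3,5-dimethoxy cross-conjugated dienones; any positional isomer of these enol ethers should behave alike in the later steps and converge to the same triketone in step 11.

## Route

Step 1
Reactants: 1 1-(2,4,6-trihydroxyphenyl)propan-1-one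
Product: 2 3,5-dihydroxy-4,4-dimethyl-2-propanoylcyclohexa-2,5-dien-1-one
Conditions: NaOMe (3.5 equiv), MeI (2.2 equiv), MeOH, 0 °C → rt
Reagents that add atoms: iodomethane, CI
Why: Dearomative C-methylation of an acylphloroglucinol polyanion; the second methyl enters at the same carbon because the mono-methyl enolate is the more electron-rich one, and limiting MeI plus the low nucleophilicity of the acidic triketone product should restrain further methylation.

Step 2
Reactants: 2 3,5-dihydroxy-4,4-dimethyl-2-propanoylcyclohexa-2,5-dien-1-one; 3 benzyl prop-2-enoate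
Product: 4 benzyl 3-(2,4-dihydroxy-3,3-dimethyl-6-oxo-5-propanoylcyclohexa-1,4-dien-1-yl)propanoate
Conditions: 3 (1.05 equiv), DBU (0.3 equiv), MeCN, 50 °C
Reagents that add atoms: none
Why: Michael addition of a cyclic 1,3-dione through its only hydrogen-bearing ring carbon; the acidic substrate protonates the ester enolate, so substoichiometric amidine base suffices, and one equivalent of 3 limits double addition.

Step 3
Reactants: 4 benzyl 3-(2,4-dihydroxy-3,3-dimethyl-6-oxo-5-propanoylcyclohexa-1,4-dien-1-yl)propanoate
Product: 5 benzyl 3-(2,4-dimethoxy-3,3-dimethyl-6-oxo-5-propanoylcyclohexa-1,4-dien-1-yl)propanoate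
Conditions: TMSCHN2 (5 equiv), PhMe–MeOH (4:1), 0 °C → rt
Reagents that add atoms: (trimethylsilyl)diazomethane, C[Si](C)(C)C=[N+]=[N-]
Why: O-Methylation of vinylogous carboxylic acids by a diazoalkane under neutral conditions; the benzyl ester and the propanoyl ketone are not touched.

Step 4
Reactants: 5 benzyl 3-(2,4-dimethoxy-3,3-dimethyl-6-oxo-5-propanoylcyclohexa-1,4-dien-1-yl)propanoate
Product: 6 3-(2,4-dimethoxy-3,3-dimethyl-6-oxo-5-propanoylcyclohexa-1,4-dien-1-yl)propanoic acid
Conditions: H2 (1 atm), 10% Pd/C, EtOAc, rt
Reagents that add atoms: none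
Why: Hydrogenolysis of a benzyl ester; the fully substituted donor–acceptor ring alkenes and the ketones should not be reduced at 1 atm, and the neutral conditions spare the vinylogous methyl esters that hydrolysis would destroy.

Step 5
Reactants: 6 3-(2,4-dimethoxy-3,3-dimethyl-6-oxo-5-propanoylcyclohexa-1,4-dien-1-yl)propanoic acid; 7 ethoxyethyne
Product: 10 rac-3-ethoxy-4-[(2,4-dimethoxy-3,3-dimethyl-6-oxo-5-propanoylcyclohexa-1,4-dien-1-yl)methyl]cyclobut-2-en-1-one, via acid chloride 8 (not isolated), via ketene 9 (not isolated)
Conditions: 1-chloro-N,N,2-trimethylprop-1-en-1-amine (1.1 equiv), CH2Cl2, 0 °C; then 7 (5 equiv), Et3N (1.3 equiv, slow addition), Et2O, 0 °C → rt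
Reagents that add atoms: none
Why: The α-chloroenamine gives acid chloride 8 without free HCl, Et3N dehydrochlorinates it to aldoketene 9, and 9 is trapped by the electron-rich alkyne in a regiospecific ketene–alkyne [2+2] cycloaddition (terminal alkyne carbon to the ketene carbonyl carbon), a known route to 3-ethoxycyclobutenones. Slow amine addition into excess 7 should disfavour ketene dimerisation; the C-4 stereocentre forms racemic and is erased in step 9.

Step 6
Reactants: 11 1-(2,4,6-trihydroxyphenyl)ethan-1-one
Product: 12 2-acetyl-3,5-dihydroxy-4,4-dimethylcyclohexa-2,5-dien-1-one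
Conditions: NaOMe (3.5 equiv), MeI (2.2 equiv), MeOH, 0 °C → rt
Reagents that add atoms: iodomethane, CI
Why: The same dearomative gem-dimethylation of an acylphloroglucinol as in step 1, with the same control by stoichiometry.

Step 7
Reactants: 7 ethoxyethyne
Product: 13 3-ethoxyprop-2-yn-1-ol
Conditions: n-BuLi (1.0 equiv), THF, −78 °C; (CH2O)n, −78 °C → rt; H2O quench
Reagents that add atoms: formaldehyde (as paraformaldehyde), C=O
Why: Deprotonation of the terminal alkyne and 1,2-addition of the lithium acetylide to formaldehyde; the basic quench avoids the acid-catalysed Meyer–Schuster rearrangement of the ynol ether carbinol.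

Step 8
Reactants: 13 3-ethoxyprop-2-yn-1-ol; 12 2-acetyl-3,5-dihydroxy-4,4-dimethylcyclohexa-2,5-dien-1-one
Product: 17 2-acetyl-6-(3-ethoxyprop-2-yn-1-yl)-3,5-dimethoxy-4,4-dimethylcyclohexa-2,5-dien-1-one, via 3-ethoxyprop-2-yn-1-yl methanesulfonate 14 (not isolated), via 3-bromo-1-ethoxyprop-1-yne 15 (not isolated), via dilithium dienolate 16 (not isolated)
Conditions: 13, MsCl, Et3N, CH2Cl2, −40 °C, then LiBr, THF, −20 °C; 12, LiOt-Bu (2.1 equiv), THF–PhMe, 0 °C, add 15, −20 °C → rt; LiOt-Bu (1.0 equiv), Me2SO4 (3 equiv), DMPU, 0 °C → rt; aq NH3–NaHCO3 work-up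
Reagents that add atoms: dimethyl sulfate, COS(=O)(=O)OC
Why: Sulfonylation and Finkelstein-type exchange give propargylic bromide 15 without acid; the dilithium dianion of 12 in a weakly polar medium should be alkylated by SN2 at its only hydrogen-bearing ring carbon. The resulting dienolate 16 is O-methylated in the same flask by the hard electrophile dimethyl sulfate with DMPU, so no acidic enol, which would add to its own ynol ether, is ever set free.

Step 9
Reactants: 10 rac-3-ethoxy-4-[(2,4-dimethoxy-3,3-dimethyl-6-oxo-5-propanoylcyclohexa-1,4-dien-1-yl)methyl]cyclobut-2-en-1-one; 17 2-acetyl-6-(3-ethoxyprop-2-yn-1-yl)-3,5-dimethoxy-4,4-dimethylcyclohexa-2,5-dien-1-one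
Product: 22 3,5-diethoxy-2-[(5-acetyl-2,4-dimethoxy-3,3-dimethyl-6-oxocyclohexa-1,4-dien-1-yl)methyl]-6-[(2,4-dimethoxy-3,3-dimethyl-6-oxo-5-propanoylcyclohexa-1,4-dien-1-yl)methyl]phenol, via vinylketene 18 (not isolated), via 4-vinylcyclobutenone 19 (not isolated), via dienylketene 20 (not isolated), via cyclohexa-2,4-dienone 21 (not isolated)
Conditions: 10 (1.3 equiv), 17 (1.0 equiv), PhMe (0.5 M), 80 °C, sealed tube, argon
Reagents that add atoms: none
Why: Heating opens 10 by conrotatory 4π cleavage of its C-1–C-4 bond, driven by release of ring strain, to vinylketene 18, with the C-4 substituent turning outward. Ynol ether 17 then adds to the ketene in a regiospecific [2+2]: its nucleophilic carbon (future B3) bonds to the ketene carbon (B4) and its oxygen-bearing carbon (B2) to the α-carbon (B1), giving 4-vinylcyclobutenone 19. 19 reopens reversibly to dienylketene 20, whose isomer with B3 and B6 cis closes ring B by thermal disrotatory 6π electrocyclisation (B5 onto B4), and cyclohexa-2,4-dienone 21 tautomerises irreversibly to phenol 22. The closest known reaction type is the Danheiser benzannulation of cyclobutenones with alkoxyalkynes; a 3-alkoxy-4-alkyl cyclobutenone with groups this large is an extension in substrate only. No stereocentre remains: the centres of 10, 19 and 21 are racemic, transient and destroyed on aromatisation. The step needs head-to-tail regiochemistry, which the polarisation of the ynol ether toward the electrophilic ketene carbon secures, and the arms cannot exchange because each is bound to a different partner and no ring–CH2 bond is broken. The medium is neutral, so the enol ethers and acyl groups of rings A and C are spectators, and 80 °C stays below the retro-ene fragmentation of the ethyl ynol ether.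

Step 10
Reactants: 22 3,5-diethoxy-2-[(5-acetyl-2,4-dimethoxy-3,3-dimethyl-6-oxocyclohexa-1,4-dien-1-yl)methyl]-6-[(2,4-dimethoxy-3,3-dimethyl-6-oxo-5-propanoylcyclohexa-1,4-dien-1-yl)methyl]phenol; 23 butanoyl chloride
Product: 24 1-{2,6-diethoxy-4-hydroxy-3-[(5-acetyl-2,4-dimethoxy-3,3-dimethyl-6-oxocyclohexa-1,4-dien-1-yl)methyl]-5-[(2,4-dimethoxy-3,3-dimethyl-6-oxo-5-propanoylcyclohexa-1,4-dien-1-yl)methyl]phenyl}butan-1-one
Conditions: 23 (1.2 equiv), TiCl4 (4 equiv), CH2Cl2, −78 → −20 °C; H2O
Reagents that add atoms: none
Why: Friedel–Crafts acylation at B1, the only unsubstituted carbon of ring B, activated by two ortho alkoxy groups and a para hydroxyl, while the acyl-dienone outer rings are too electron-poor for C-acylation. Low temperature and the titanium phenoxide at B4 should keep O-acylation and attack at substituted carbons behind C–H substitution; any ether lost to the Lewis acid only anticipates step 11.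

Step 11
Reactants: 24 1-{2,6-diethoxy-4-hydroxy-3-[(5-acetyl-2,4-dimethoxy-3,3-dimethyl-6-oxocyclohexa-1,4-dien-1-yl)methyl]-5-[(2,4-dimethoxy-3,3-dimethyl-6-oxo-5-propanoylcyclohexa-1,4-dien-1-yl)methyl]phenyl}butan-1-one
Product: 25 1-{2,4,6-trihydroxy-3-[(5-acetyl-2,4-dihydroxy-3,3-dimethyl-6-oxocyclohexa-1,4-dien-1-yl)methyl]-5-[(2,4-dihydroxy-3,3-dimethyl-6-oxo-5-propanoylcyclohexa-1,4-dien-1-yl)methyl]phenyl}butan-1-one (CNP0315613.0)
Conditions: BCl3 (12 equiv), n-Bu4NI (8 equiv), CH2Cl2, −78 °C → rt; H2O
Reagents that add atoms: none
Why: Lewis-acid ether cleavage: boron binds the chelating carbonyl–ether pairs and iodide removes the alkyl groups by SN2, which should cleave the four vinylogous methyl esters and both aryl ethyl ethers. BCl3 alone would stop after the first ortho ether once the ketone is held in a boron chelate. Low temperature without protic acid should spare the bridges, and aqueous work-up hydrolyses the borates to 25.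

## Compound list

1 | 1-(2,4,6-trihydroxyphenyl)propan-1-one | CCC(=O)c1c(O)cc(O)cc1O | starting material
2 | 3,5-dihydroxy-4,4-dimethyl-2-propanoylcyclohexa-2,5-dien-1-one | CCC(=O)C1=C(O)C(C)(C)C(O)=CC1=O | intermediate
3 | benzyl prop-2-enoate | C=CC(=O)OCc1ccccc1 | starting material
4 | benzyl 3-(2,4-dihydroxy-3,3-dimethyl-6-oxo-5-propanoylcyclohexa-1,4-dien-1-yl)propanoate | CCC(=O)C1=C(O)C(C)(C)C(O)=C(CCC(=O)OCc2ccccc2)C1=O | intermediate
5 | benzyl 3-(2,4-dimethoxy-3,3-dimethyl-6-oxo-5-propanoylcyclohexa-1,4-dien-1-yl)propanoate | CCC(=O)C1=C(OC)C(C)(C)C(OC)=C(CCC(=O)OCc2ccccc2)C1=O | intermediate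
6 | 3-(2,4-dimethoxy-3,3-dimethyl-6-oxo-5-propanoylcyclohexa-1,4-dien-1-yl)propanoic acid | CCC(=O)C1=C(OC)C(C)(C)C(OC)=C(CCC(=O)O)C1=O | intermediate
7 | ethoxyethyne | CCOC#C | starting material
8 | 3-(2,4-dimethoxy-3,3-dimethyl-6-oxo-5-propanoylcyclohexa-1,4-dien-1-yl)propanoyl chloride | CCC(=O)C1=C(OC)C(C)(C)C(OC)=C(CCC(Cl)=O)C1=O | intermediate
9 | 3-(2,4-dimethoxy-3,3-dimethyl-6-oxo-5-propanoylcyclohexa-1,4-dien-1-yl)prop-1-en-1-one (aldoketene) | CCC(=O)C1=C(OC)C(C)(C)C(OC)=C(CC=C=O)C1=O | intermediate
10 | rac-3-ethoxy-4-[(2,4-dimethoxy-3,3-dimethyl-6-oxo-5-propanoylcyclohexa-1,4-dien-1-yl)methyl]cyclobut-2-en-1-one (racemic at C-4) | CCOC1=CC(=O)C1CC2=C(OC)C(C)(C)C(OC)=C(C(=O)CC)C2=O | intermediate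
11 | 1-(2,4,6-trihydroxyphenyl)ethan-1-one | CC(=O)c1c(O)cc(O)cc1O | starting material
12 | 2-acetyl-3,5-dihydroxy-4,4-dimethylcyclohexa-2,5-dien-1-one | CC(=O)C1=C(O)C(C)(C)C(O)=CC1=O | intermediate
13 | 3-ethoxyprop-2-yn-1-ol | CCOC#CCO | intermediate
14 | 3-ethoxyprop-2-yn-1-yl methanesulfonate | CCOC#CCOS(C)(=O)=O | intermediate
15 | 3-bromo-1-ethoxyprop-1-yne | CCOC#CCBr | intermediate
16 | dilithium dienolate of 2-acetyl-6-(3-ethoxyprop-2-yn-1-yl)-3,5-dihydroxy-4,4-dimethylcyclohexa-2,5-dien-1-one | [Li+].[Li+].CCOC#CCC1=C([O-])C(C)(C)C([O-])=C(C(C)=O)C1=O | intermediate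
17 | 2-acetyl-6-(3-ethoxyprop-2-yn-1-yl)-3,5-dimethoxy-4,4-dimethylcyclohexa-2,5-dien-1-one | CCOC#CCC1=C(OC)C(C)(C)C(OC)=C(C(C)=O)C1=O | intermediate
18 | (3Z)-5-(2,4-dimethoxy-3,3-dimethyl-6-oxo-5-propanoylcyclohexa-1,4-dien-1-yl)-3-ethoxypenta-1,3-dien-1-one (vinylketene) | O=C=C/C(OCC)=C/CC1=C(OC)C(C)(C)C(OC)=C(C(=O)CC)C1=O | intermediate
19 | rac-2-[(5-acetyl-2,4-dimethoxy-3,3-dimethyl-6-oxocyclohexa-1,4-dien-1-yl)methyl]-3-ethoxy-4-[(1Z)-3-(2,4-dimethoxy-3,3-dimethyl-6-oxo-5-propanoylcyclohexa-1,4-dien-1-yl)-1-ethoxyprop-1-en-1-yl]cyclobut-2-en-1-one (racemic at C-4) | O=C1C(CC2=C(OC)C(C)(C)C(OC)=C(C(C)=O)C2=O)=C(OCC)C1/C(OCC)=C/CC3=C(OC)C(C)(C)C(OC)=C(C(=O)CC)C3=O | intermediate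
20 | (3E,5Z)-2-[(5-acetyl-2,4-dimethoxy-3,3-dimethyl-6-oxocyclohexa-1,4-dien-1-yl)methyl]-7-(2,4-dimethoxy-3,3-dimethyl-6-oxo-5-propanoylcyclohexa-1,4-dien-1-yl)-3,5-diethoxyhepta-1,3,5-trien-1-one (dienylketene) | O=C=C(CC2=C(OC)C(C)(C)C(OC)=C(C(C)=O)C2=O)/C(OCC)=C\C(OCC)=C\CC3=C(OC)C(C)(C)C(OC)=C(C(=O)CC)C3=O | intermediate
21 | rac-2-[(5-acetyl-2,4-dimethoxy-3,3-dimethyl-6-oxocyclohexa-1,4-dien-1-yl)methyl]-6-[(2,4-dimethoxy-3,3-dimethyl-6-oxo-5-propanoylcyclohexa-1,4-dien-1-yl)methyl]-3,5-diethoxycyclohexa-2,4-dien-1-one (racemic at C-6) | O=C1C(CC2=C(OC)C(C)(C)C(OC)=C(C(C)=O)C2=O)=C(OCC)C=C(OCC)C1CC3=C(OC)C(C)(C)C(OC)=C(C(=O)CC)C3=O | intermediate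
22 | 3,5-diethoxy-2-[(5-acetyl-2,4-dimethoxy-3,3-dimethyl-6-oxocyclohexa-1,4-dien-1-yl)methyl]-6-[(2,4-dimethoxy-3,3-dimethyl-6-oxo-5-propanoylcyclohexa-1,4-dien-1-yl)methyl]phenol | CCOc1cc(OCC)c(CC2=C(OC)C(C)(C)C(OC)=C(C(=O)CC)C2=O)c(O)c1CC1=C(OC)C(C)(C)C(OC)=C(C(C)=O)C1=O | intermediate
23 | butanoyl chloride | CCCC(Cl)=O | starting material
24 | 1-{2,6-diethoxy-4-hydroxy-3-[(5-acetyl-2,4-dimethoxy-3,3-dimethyl-6-oxocyclohexa-1,4-dien-1-yl)methyl]-5-[(2,4-dimethoxy-3,3-dimethyl-6-oxo-5-propanoylcyclohexa-1,4-dien-1-yl)methyl]phenyl}butan-1-one | CCCC(=O)c1c(OCC)c(CC2=C(OC)C(C)(C)C(OC)=C(C(C)=O)C2=O)c(O)c(CC2=C(OC)C(C)(C)C(OC)=C(C(=O)CC)C2=O)c1OCC | intermediate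
25 | 1-{2,4,6-trihydroxy-3-[(5-acetyl-2,4-dihydroxy-3,3-dimethyl-6-oxocyclohexa-1,4-dien-1-yl)methyl]-5-[(2,4-dihydroxy-3,3-dimethyl-6-oxo-5-propanoylcyclohexa-1,4-dien-1-yl)methyl]phenyl}butan-1-one (CNP0315613.0) | CCCC(=O)c1c(O)c(CC2=C(O)C(C)(C)C(O)=C(C(C)=O)C2=O)c(O)c(CC2=C(O)C(C)(C)C(O)=C(C(=O)CC)C2=O)c1O | target

## Step count and least certain steps

Total step count: 11. Longest linear sequence: 8 steps (steps 1, 2, 3, 4, 5, 9, 10, 11).

Step 9 (key step). The most likely failures are slow capture of the vinylketene by the hindered, internal ynol ether, so that the ketene recloses or oligomerises; retro-ene loss of ethylene from the ynol ether if the temperature must be raised to drive the second ring opening; and acylation of the new phenol by ketene intermediates. The fallback leaves the cycloaddition logic for classical methylene transfer; it sets out from 12 and 2 and returns at 25.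
- 12 with formaldehyde and piperidine should give the Mannich base 2-acetyl-3,5-dihydroxy-4,4-dimethyl-6-(piperidin-1-ylmethyl)cyclohexa-2,5-dien-1-one F2.
- Warming F2 with an excess of purchased 1-(2,4,6-trihydroxyphenyl)butan-1-one F1 should give, by loss of piperidine and conjugate addition, the two-ring compound 2-acetyl-6-[(3-butanoyl-2,4,6-trihydroxyphenyl)methyl]-3,5-dihydroxy-4,4-dimethylcyclohexa-2,5-dien-1-one F3.
- 2 is aminomethylated in the same way to 3,5-dihydroxy-4,4-dimethyl-6-(piperidin-1-ylmethyl)-2-propanoylcyclohexa-2,5-dien-1-one F4, and F4 with F3 should give 25.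
- The cost is statistical over-alkylation and possible exchange of arms, to be met by stoichiometry and chromatography.

Step 8. The propargylic bromide may ionise or rearrange before the C–C bond forms, since the ethoxy group stabilises the cation. O-alkylation may compete with C-alkylation, and any transient acidification would let an enol add to the ynol ether. The fallback replaces the covalent halide by a preformed ammonium salt built by a Mannich reaction; it sets out from 7 and 12 and returns at 16, hence 17.
- The lithium salt of 7 added to dimethyl(methylidene)ammonium iodide should give 3-ethoxy-N,N-dimethylprop-2-yn-1-amine F5.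
- Iodomethane converts F5 into the crystalline (3-ethoxyprop-2-yn-1-yl)trimethylammonium iodide F6.
- The dilithium dianion of 12 is alkylated by F6 in THF–DMPU with loss of trimethylamine to give 16, which is methylated as in step 8.

Step 5. Dimerisation of the aldoketene, or acylation of the neighbouring enol ether oxygen by the acid chloride, may outrun the intermolecular [2+2]. The fallback generates the same ketene without amine or a three-carbon acid chloride, by a Wolff rearrangement; it sets out from 2 and returns at 9, hence 10.
- C-Alkylation of 2 with benzyl bromoacetate should give benzyl 2-(2,4-dihydroxy-3,3-dimethyl-6-oxo-5-propanoylcyclohexa-1,4-dien-1-yl)acetate F7.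
- TMSCHN2 gives the bis(methyl enol ether) benzyl 2-(2,4-dimethoxy-3,3-dimethyl-6-oxo-5-propanoylcyclohexa-1,4-dien-1-yl)acetate F8.
- Hydrogenolysis gives 2-(2,4-dimethoxy-3,3-dimethyl-6-oxo-5-propanoylcyclohexa-1,4-dien-1-yl)acetic acid F9.
- Its mixed anhydride with isobutyl chloroformate and diazomethane gives the diazoketone 1-diazo-3-(2,4-dimethoxy-3,3-dimethyl-6-oxo-5-propanoylcyclohexa-1,4-dien-1-yl)propan-2-one F10.
- Irradiation of F10 with visible light (about 450 nm, to avoid exciting the dienone) in the presence of excess 7 should give 9 and then 10.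

Step 10. O-acylation of the hindered phenol, or of enols unmasked by the Lewis acid, may compete. Attack at B3 or B5 with loss of an arm is possible, as is Lewis-acid-induced pyran closure of the B4 oxygen onto an enol ether carbon. The fallback reverses the order of the end game and also replaces step 11; it sets out from 22 and returns at 25.
- BBr3 in CH2Cl2 at low temperature removes all six alkyl groups to give the free des-butanoyl trimer 2-acetyl-6-({2,4,6-trihydroxy-3-[(2,4-dihydroxy-3,3-dimethyl-6-oxo-5-propanoylcyclohexa-1,4-dien-1-yl)methyl]phenyl}methyl)-3,5-dihydroxy-4,4-dimethylcyclohexa-2,5-dien-1-one F11.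
- A Houben–Hoesch reaction with butanenitrile, HCl and ZnCl2 in ether should acylate the single free ring B carbon through the ketiminium chloride F12, which aqueous hydrolysis converts into 25.

## Further compounds

F1 | step 9 | 1-(2,4,6-trihydroxyphenyl)butan-1-one | CCCC(=O)c1c(O)cc(O)cc1O
F2 | step 9 | 2-acetyl-3,5-dihydroxy-4,4-dimethyl-6-(piperidin-1-ylmethyl)cyclohexa-2,5-dien-1-one | CC(=O)C1=C(O)C(C)(C)C(O)=C(CN2CCCCC2)C1=O
F3 | step 9 | 2-acetyl-6-[(3-butanoyl-2,4,6-trihydroxyphenyl)methyl]-3,5-dihydroxy-4,4-dimethylcyclohexa-2,5-dien-1-one | CCCC(=O)c1c(O)cc(O)c(CC2=C(O)C(C)(C)C(O)=C(C(C)=O)C2=O)c1O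
F4 | step 9 | 3,5-dihydroxy-4,4-dimethyl-6-(piperidin-1-ylmethyl)-2-propanoylcyclohexa-2,5-dien-1-one | CCC(=O)C1=C(O)C(C)(C)C(O)=C(CN2CCCCC2)C1=O
F5 | step 8 | 3-ethoxy-N,N-dimethylprop-2-yn-1-amine | CCOC#CCN(C)C
F6 | step 8 | (3-ethoxyprop-2-yn-1-yl)trimethylammonium iodide | CCOC#CC[N+](C)(C)C.[I-]
F7 | step 5 | benzyl 2-(2,4-dihydroxy-3,3-dimethyl-6-oxo-5-propanoylcyclohexa-1,4-dien-1-yl)acetate | CCC(=O)C1=C(O)C(C)(C)C(O)=C(CC(=O)OCc2ccccc2)C1=O
F8 | step 5 | benzyl 2-(2,4-dimethoxy-3,3-dimethyl-6-oxo-5-propanoylcyclohexa-1,4-dien-1-yl)acetate | CCC(=O)C1=C(OC)C(C)(C)C(OC)=C(CC(=O)OCc2ccccc2)C1=O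
F9 | step 5 | 2-(2,4-dimethoxy-3,3-dimethyl-6-oxo-5-propanoylcyclohexa-1,4-dien-1-yl)acetic acid | CCC(=O)C1=C(OC)C(C)(C)C(OC)=C(CC(=O)O)C1=O
F10 | step 5 | 1-diazo-3-(2,4-dimethoxy-3,3-dimethyl-6-oxo-5-propanoylcyclohexa-1,4-dien-1-yl)propan-2-one | CCC(=O)C1=C(OC)C(C)(C)C(OC)=C(CC(=O)C=[N+]=[N-])C1=O
F11 | step 10 | 2-acetyl-6-({2,4,6-trihydroxy-3-[(2,4-dihydroxy-3,3-dimethyl-6-oxo-5-propanoylcyclohexa-1,4-dien-1-yl)methyl]phenyl}methyl)-3,5-dihydroxy-4,4-dimethylcyclohexa-2,5-dien-1-one | Oc1cc(O)c(CC2=C(O)C(C)(C)C(O)=C(C(=O)CC)C2=O)c(O)c1CC1=C(O)C(C)(C)C(O)=C(C(C)=O)C1=O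
F12 | step 10 | butan-1-iminium chloride of 25 (C=NH2+ in place of the butanoyl C=O) | CCCC(=[NH2+])c1c(O)c(CC2=C(O)C(C)(C)C(O)=C(C(C)=O)C2=O)c(O)c(CC2=C(O)C(C)(C)C(O)=C(C(=O)CC)C2=O)c1O.[Cl-]
A1 | alternative 1 | 2-acetyl-6-{[2,4-bis(benzyloxy)-6-hydroxyphenyl]methyl}-3,5-dihydroxy-4,4-dimethylcyclohexa-2,5-dien-1-one | CC(=O)C1=C(O)C(C)(C)C(O)=C(Cc2c(O)cc(OCc3ccccc3)cc2OCc2ccccc2)C1=O
A2 | alternative 1 | 5,7-bis(benzyloxy)-3,4-dihydro-2H-chromen-2-one | O=C1CCc2c(OCc3ccccc3)cc(OCc3ccccc3)cc2O1
A3 | alternative 1 | 3,3,6-trimethyl-2H-pyran-2,4(3H)-dione | CC1=CC(=O)C(C)(C)C(=O)O1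
A4 | alternative 2 | tri-O-benzyl ether of 25 (benzyl on the three ring B oxygens) | CCCC(=O)c1c(OCc2ccccc2)c(CC2=C(O)C(C)(C)C(O)=C(C(C)=O)C2=O)c(OCc2ccccc2)c(CC2=C(O)C(C)(C)C(O)=C(C(=O)CC)C2=O)c1OCc1ccccc1
A5 | alternative 2 | dimethyl bis-isoxazole precursor: 1-[2,4,6-tris(benzyloxy)phenyl]butan-1-one bearing at C-3 a 4-methoxy-3,3-dimethyl-2,4-dioxo-1-(3-methylisoxazol-5-yl)butyl-methyl arm and at C-5 the 3-ethylisoxazol-5-yl analogue (mixture of diastereomers) | CCCC(=O)c1c(OCc2ccccc2)c(CC(c2cc(C)no2)C(=O)C(C)(C)C(=O)OC)c(OCc2ccccc2)c(CC(c2cc(CC)no2)C(=O)C(C)(C)C(=O)OC)c1OCc1ccccc1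
A6 | alternative 3 | 1-{2-ethoxy-4,6-dihydroxy-5-[(5-acetyl-2,4-dimethoxy-3,3-dimethyl-6-oxocyclohexa-1,4-dien-1-yl)methyl]-3-[(2,4-dimethoxy-3,3-dimethyl-6-oxo-5-propanoylcyclohexa-1,4-dien-1-yl)methyl]phenyl}butan-1-one | CCCC(=O)c1c(O)c(CC2=C(OC)C(C)(C)C(OC)=C(C(C)=O)C2=O)c(O)c(CC2=C(OC)C(C)(C)C(OC)=C(C(=O)CC)C2=O)c1OCC
A7 | alternative 3 | 1-methoxy-1,3-bis(trimethylsilyloxy)buta-1,3-diene bearing the ring A methyl arm at C-2 and the ring C methyl arm at C-4 | COC(O[Si](C)(C)C)=C(CC1=C(OC)C(C)(C)C(OC)=C(C(C)=O)C1=O)C(O[Si](C)(C)C)=CCC1=C(OC)C(C)(C)C(OC)=C(C(=O)CC)C1=O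
A8 | alternative 3 | 1-ethoxyhex-1-yn-3-one | CCCC(=O)C#COCC
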